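## Retrosynthetic overview

1. Lepidine C comes from its bis-N-SEM derivative by deprotection. All four rings (two arenes, two imidazoles) are bought intact, so no ring is formed in the route.
2. Key cut: both ArCH2–C2(imidazole) bonds are made at once. Each CH2 carbon starts as an aldehyde carbon and is inverted to a benzyl-anion equivalent as its NH2-hydrazone. It is joined to the C2-electrophile 2-bromo-1-SEM-imidazole, and loss of N2 gives the CH2 level directly, so no deoxygenation step is needed.
3. The dialdehyde comes from SNAr diaryl ether formation between 2-fluoro-5-methoxybenzaldehyde and 3-hydroxybenzaldehyde.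
4. Order: diaryl ether, then twofold C–C coupling, then SEM removal.

Assumption: the SMILES holds no stereocentre, so lepidine C is achiral and needs no enantiocontrol. The two NH tautomers of each imidazole are the same compound.

SEM = CH2OCH2CH2SiMe3.

## Route

Step 1
Reactants: 1 2-fluoro-5-methoxybenzaldehyde; 2 3-hydroxybenzaldehyde
Product: 3 2-(3-formylphenoxy)-5-methoxybenzaldehyde
Conditions: K2CO3 (1.5 equiv), DMA, 150 °C, 18 h, N2
Reagents that add atoms: none
Why: Nucleophilic aromatic substitution (SNAr), in which the ortho-formyl group stabilises the Meisenheimer adduct and fluoride is the best leaving group, so the deactivating para-methoxy group is overcome at 150 °C; no stereocentre is formed.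

Step 2
Reactants: 4 2-bromo-1H-imidazole
Product: 6 2-bromo-1-{[2-(trimethylsilyl)ethoxy]methyl}-1H-imidazole, via sodium 2-bromoimidazolide 5 (not isolated)
Conditions: NaH (1.1 equiv), THF, 0 °C, 30 min; then SEMCl (1.05 equiv), 0 °C to rt, 2 h
Reagents that add atoms: sodium hydride, [Na+].[H-] (its sodium sits only in intermediate 5); 2-(trimethylsilyl)ethoxymethyl chloride (SEMCl), C[Si](C)(C)CCOCCl
Why: N-alkylation (SN2 at the chloromethyl ether) of the symmetrical imidazolide gives a single regioisomer, and SEM masks the acidic N–H that would consume base and bind nickel in step 3.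

Step 3
Reactants: 3 2-(3-formylphenoxy)-5-methoxybenzaldehyde; 6 2-bromo-1-{[2-(trimethylsilyl)ethoxy]methyl}-1H-imidazole (3.0 equiv)
Product: 8 1-SEM-2-[3-(4-methoxy-2-{[1-SEM-imidazol-2-yl]methyl}phenoxy)benzyl]imidazole (bis-N-SEM-lepidine C), via bis-hydrazone 7 (not isolated)
Conditions: 3 added to N2H4·H2O (6 equiv), THF, rt, 1 h; Na2SO4, excess N2H4 stripped at rt (toluene chase); crude 7 in THF added over 4 h to 6, Ni(cod)2 (20 mol %), PMe3 (40 mol %), LiOt-Bu (5 equiv), THF/1,4-dioxane, 80 °C, 16 h, Ar
Reagents that add atoms: hydrazine hydrate, NN.O (its nitrogen atoms sit only in intermediate 7 and leave as N2; none stays in 8)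
Why: Proposed new method: the NH2-hydrazone turns each electrophilic aldehyde carbon into a benzyl-anion equivalent, because oxidative addition of the C2–Br bond of 6 to zerovalent nickel, binding and deprotonation of the hydrazone on the divalent nickel centre, a 1,3-proton shift to a nickel diazenide, loss of N2 to a benzyl(imidazol-2-yl)nickel species and reductive elimination forge the CH2–C2 bond directly at the methylene level; the closest known reaction type is the Ni(cod)2/PMe3-catalysed Wolff–Kishner-type cross-coupling of aryl aldehyde hydrazones with aryl bromides, extended here to a 2-bromoazole and to two sites in one operation, with the aryl ether C–O bonds untouched beside the far more reactive C–Br bond and no stereocentre formed.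

Step 4
Reactants: 8 bis-N-SEM-lepidine C
Product: 9 lepidine C, 2-[3-(2-{[1H-imidazol-2-yl]methyl}-4-methoxyphenoxy)benzyl]-1H-imidazole
Conditions: 4 M aq HCl/EtOH (1:1), 75 °C, 5 h; then aq NaOH to pH 9, extraction with CHCl3/i-PrOH
Reagents that add atoms: none
Why: Acid hydrolysis of the two N,O-acetals (SEM cleavage) frees both N–H groups, while the aryl methyl ether, the diaryl ether and the benzylic CH2 groups are inert to hot aqueous HCl; no stereocentre is involved.

## Compound list

1 | 2-fluoro-5-methoxybenzaldehyde | COc1ccc(F)c(C=O)c1 | starting material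
2 | 3-hydroxybenzaldehyde | O=Cc1cccc(O)c1 | starting material
3 | 2-(3-formylphenoxy)-5-methoxybenzaldehyde | COc1ccc(Oc2cccc(C=O)c2)c(C=O)c1 | intermediate
4 | 2-bromo-1H-imidazole | Brc1ncc[nH]1 | starting material
5 | sodium 2-bromoimidazolide | [Na+].Brc1ncc[n-]1 | intermediate (not isolated)
6 | 2-bromo-1-{[2-(trimethylsilyl)ethoxy]methyl}-1H-imidazole | C[Si](C)(C)CCOCn1ccnc1Br | intermediate
7 | (E,E)-bis-hydrazone of 3 | COc1ccc(Oc2cccc(/C=N/N)c2)c(/C=N/N)c1 | intermediate (not isolated)
8 | bis-N-SEM-lepidine C | COc1ccc(Oc2cccc(Cc3nccn3COCC[Si](C)(C)C)c2)c(Cc2nccn2COCC[Si](C)(C)C)c1 | intermediate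
9 | lepidine C (achiral) | COc1ccc(Oc2cccc(Cc3ncc[nH]3)c2)c(Cc2ncc[nH]2)c1 | target

## Step count

Total step count: 4.
Longest linear sequence: 3 (steps 1, 3 and 4). Step 2 runs in parallel.

## Steps most likely to fail

**Step 3 (highest risk).**
- The bis-hydrazone must be the limiting partner, and both of its sites must couple.
- Competing paths are plain Wolff–Kishner reduction to ArCH3, azine oligomers, and N-arylation.
- Nickel may also be trapped by imidazole N3 or as a stable imidazol-2-yl nickel complex.
- The fallback sets out from dialdehyde 3 and comes back to the route at 8.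
- Commercial 1-SEM-imidazole (C[Si](C)(C)CCOCn1ccnc1) is deprotonated at C2 with n-BuLi (THF, −78 °C) to 2-lithio-1-SEM-imidazole F1, a carbanion at the amidine carbon.
- About 2.3 equiv of it add to both formyl groups of 3. An NH4Cl quench then gives the bis-carbinol F2, a mixture of diastereomers whose two centres are erased later.
- SOCl2 in CH2Cl2 (0 °C to rt) turns it into the bis-chloride F3.
- Zinc dust in AcOH at rt reduces both C–Cl bonds, which lie alpha to the imidazole C=N, to CH2 and gives 8.

**Step 1.**
- The methoxy group para to fluorine slows the SNAr, and two free aldehydes must survive 150 °C in base.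
- The fallback sets out from 2 and comes back at 3.
- Compound 2 is joined to commercial 2-bromo-5-methoxybenzaldehyde (COc1ccc(Br)c(C=O)c1) by a copper-catalysed Ullmann-type ether coupling: CuBr (10 mol %), picolinic acid (20 mol %), K3PO4, DMSO, 90 °C.
- The C–O bond forms at the metal, so it does not depend on an electron-poor ring.
- This way makes no compound outside the list (F0).

**Step 4.**
- SEM cleavage on imidazoles can stall at the N-hydroxymethyl stage.
- The released formaldehyde can re-add to the product, and the polar bis-imidazole is hard to extract.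
- The fallback sets out from 4 and comes back at 9.
- Compound 4 is alkylated with 4-methoxybenzyl chloride (K2CO3, DMF, rt) to 2-bromo-1-(4-methoxybenzyl)imidazole F4.
- F4 is coupled with bis-hydrazone 7 under the step 3 conditions to bis-N-PMB-lepidine C F5.
- Both PMB groups are then removed as benzylic cations with TFA/anisole and catalytic TfOH at 70 °C. This SN1-type cleavage releases no formaldehyde and gives 9.

## Further compounds

F1 | step 3 | 2-lithio-1-{[2-(trimethylsilyl)ethoxy]methyl}imidazole | [Li]c1nccn1COCC[Si](C)(C)C
F2 | step 3 | bis-carbinol, [1-SEM-imidazol-2-yl](aryl)methanol at both benzylic positions, mixture of diastereomers | COc1ccc(Oc2cccc(C(O)c3nccn3COCC[Si](C)(C)C)c2)c(C(O)c2nccn2COCC[Si](C)(C)C)c1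
F3 | step 3 | bis-chloride, chloride in place of each hydroxyl of F2, mixture of diastereomers | COc1ccc(Oc2cccc(C(Cl)c3nccn3COCC[Si](C)(C)C)c2)c(C(Cl)c2nccn2COCC[Si](C)(C)C)c1
F0 | step 1 | none | none
F4 | step 4 | 2-bromo-1-(4-methoxybenzyl)-1H-imidazole | COc1ccc(Cn2ccnc2Br)cc1
F5 | step 4 | bis-N-(4-methoxybenzyl)-lepidine C | COc1ccc(Oc2cccc(Cc3nccn3Cc3ccc(OC)cc3)c2)c(Cc2nccn2Cc2ccc(OC)cc2)c1
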